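I began from a ratio: the fraction of target lost per minute over the fraction of the charge converted per minute. Target made early decays while the rest is still being made, so I reckoned only the small shortfall below the whole charge.

| setting | north | north-east | south-west | flask |
|---|---|---|---|---|
| substrate | 0.0050 M | 0.020 M | 0.010 M | 0.010 M |
| free catalyst | 0.3 mol% | 0.3 mol% | 0.45 mol% | 0.3 mol% |
| remark | run made earlier | run made earlier | run made earlier |  |
| time |  |  |  | 40 min |

| run | time / min | target / % | substrate / % |
|---|---|---|---|
| north | 1.33 | 35 | 65 |
| north | 3.00 | 69 | 30 |
| north | 8.00 | 92 | 0 |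
| north | 15.0 | 84 | 1 |
| north | 40.0 | 66 | 0 |
| north-east | 1.33 | 44 | 58 |
| north-east | 3.00 | 87 | 11 |
| north-east | 8.00 | 97 | 0 |
| north-east | 15.0 | 94 | 1 |
| north-east | 40.0 | 81 | 0 |
| south-west | 1.33 | 55 | 43 |
| south-west | 3.00 | 95 | 1 |
| south-west | 8.00 | 92 | 1 |
| south-west | 15.0 | 88 | 0 |
| south-west | 40.0 | 70 | 2 |

(readings scatter by 2 percentage points)

- the earlier runs were read with a standard deviation of 2 percentage points
- a reading or a percentage of target counts all its forms, free or not

* time, not beyond 40 min, at which the flask holds most target
* the amount of target, in percent of the substrate charged, at that time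

The south-west run has the flask's substrate concentration. Its target readings went from 95 % at 3.00 min to 70 % at 40.0 min, so I read a first-order loss of 0.00825 min⁻¹. Its substrate reading was 43 % at 1.33 min, so I read its conversion, as a fraction of the charge, at 0.429 min⁻¹. I assumed this scales with loading, which gave the flask 0.286 min⁻¹. A straight fall at that rate ends at 3.50 min. I guessed a slow tail of 1.75 min, which put the flask's peak near 5.25 min. In my estimate for the flask, making was centred at 1.75 min, so target had waited 3.50 min on average by the peak. The flask's estimated shortfall was then 2.89 %: the loss ratio, the inverse of a selectivity factor. My figure for the flask's peak was therefore 97.1 %.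

The forecast, from “The substrate falls almost linearly, so it follows near-saturated catalysis”, gave 96 % at 4.7 min. That is lower than my amount and earlier than my time.

The flask gave 95.8 % at 5.21 min, all forms of target counted.

    crystals ⇌ target, rate k1*(cs1 - [target]) while solid is left; crystals form when [target] > cs1 (solubility = 7.70 mM, k = 0.0370 s⁻¹)
    catalyst intermediate → free catalyst + target (k = 2.00 s⁻¹)
    substrate + free catalyst ⇌ catalyst intermediate (K = 2300 M⁻¹, k = 1700 M⁻¹ s⁻¹)
    target ⇌ isomer of the product (K = 1.30, k = 2.10 × 10⁻⁴ s⁻¹)

The flask's shortfall was 4.20 %, more than the loss ratio, with 3.78 % standing as isomer of the product and 0.429 % as substrate at 5.21 min. The neighbouring flask is the same flask with 0.12 mol% of free catalyst, so by my scaling it converted 0.114 min⁻¹, slower than the flask. Its loss ratio came to 7.22 %, which put its peak near 92.8 %. The highest amount of target simulated in that neighbouring flask was 90.9 %.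

The readings are calculated with made-up constants; the scatter is artificial.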